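The data were computed on assumed constants; the scatter is artificial.

Decide first what the partner charge allows, then follow this flask by one number instead of two.

| flask | starting material | partner | capture agent | scavenger | free catalyst | remark | time |
|---|---|---|---|---|---|---|---|
| red | 0.057 M | 0.90 equiv (fed, over 2.0 h) | 2.9 mM | 1.5 equiv | 3.5 mol% | run made earlier |  |
| blue | 0.057 M | 0.90 equiv (fed, over 2.0 h) | 4.3 mM | 1.5 equiv | 3.5 mol% | run made earlier |  |
| flask | 0.057 M | 0.900 equiv (fed, over 2.0 h) | 5.70 mM | 1.50 equiv | 3.5 mol% |  | 2.5 d |

| run | time / h | starting material / % | target / % |
|---|---|---|---|
| red | 10.0 | 59.3 | 38.9 |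
| red | 20.0 | 35.3 | 62.5 |
| red | 30.0 | 23.7 | 74.9 |
| red | 40.0 | 17.9 | 81.8 |
| red | 50.0 | 14.0 | 85.1 |
| blue | 4.00 | 82.1 | 14.9 |
| blue | 12.0 | 53.8 | 43.9 |
| blue | 20.0 | 35.9 | 61.3 |
| blue | 30.0 | 24.3 | 73.6 |
| blue | 50.0 | 14.8 | 83.5 |

(scatter of a reading: 0.3 percentage points)

- the reaction counts as stopped when no species that holds the starting material changes by six tenths of a point or more over the second half of the time

- at 2.5 d, what has stopped the reaction, if anything has (forward and back rates have come level / all of the starting material has reacted / it is still moving / the partner has run out first / no working catalyst is left)
- how much of the starting material has reacted by 2.5 d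
- how much target there is at 2.5 d, in percent of the starting material charged

Take the main step by itself: one starting material takes up one partner, so the rate at which starting material falls divided by the rate at which partner falls is one, and time drops out. Counting the feed as complete, the surplus, which is starting material minus partner in percent of the starting material charged, is 10.0%. Conversion and target therefore head for about 90.0%, with partner as the limiting reagent, and a reading minus the surplus is my estimate of the partner left, an estimate that ignores starting material held on catalyst or as adduct.

Now add the pace. In the red run, this estimate falls from 25 percentage points at 20.0 h to 7.9 points at 40.0 h, a pseudo-first-order loss of 0.0582 h⁻¹. Carried to 2.5 d, that gives my conversion of 87.5%.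

Then add the capture agent. In the blue run, the estimate goes from 26 points at 20.0 h to 4.8 points at 50.0 h, a loss of 0.0562 h⁻¹, slower than red, though these are readings with their scatter. The flask's charge lies one equal step beyond blue, so I continue the trend: a pace of 0.0542 h⁻¹ from 5.6 points at 50.0 h. My conversion becomes 86.7%. Blue's last reading leaves 1.7 points as neither starting material nor target, so I expect 85.0% target. Starting material falls about 11 points over the second half, taking blue's reading at 30.0 h as the start, against the 0.6 of the stopping rule, so I call the flask still moving.

The forecast subtracts the same 10 and gives it is still moving, conversion 87% and target 84.8%: “the reaction is still moving, approaching the 90% partner ceiling”.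

The flask gives it is still moving, conversion 86.6% and target 85.0%.

    starting material + free catalyst ⇌ catalyst intermediate A (K = 46.0 L mol⁻¹, k = 1.70 L mol⁻¹ min⁻¹)
    catalyst intermediate B + capture agent → trapped intermediate (k = 0.230 L mol⁻¹ min⁻¹)
    catalyst intermediate C → free catalyst + target (k = 0.140 min⁻¹)
    partner → decomposition product (k = 1.10 × 10⁻⁶ min⁻¹)
    scavenger + released group → scavenged by-product (k = 3.70 L mol⁻¹ min⁻¹)
    catalyst intermediate B ⇌ released group + catalyst intermediate C (K = 0.150 M, k = 0.110 min⁻¹)
    partner + catalyst intermediate A → catalyst intermediate B (k = 2.10 L mol⁻¹ min⁻¹)
    starting material + released group ⇌ idle adduct, settled at all times (K = 36.0 L mol⁻¹)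

The flask has not come to rest at 2.5 d: 4.4% of its partner charge remains, and the largest change over the second half is 12 points. In the neighbouring flask with 0.023 M of starting material, the end state of starting material 35.1% less partner 26 points gives a difference of 9.6 points, close to the surplus of 10.0%. Left until 25.0 d, the flask's target climbs to 88.9%, against the 90.0% of target the partner charge allows, and its conversion to 90.4%, with partner at 0% and starting material at 9.60%.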